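# Proposed synthesis of CNP0208188.1: (R,E)-1-(2,4-dihydroxyphenyl)-3,7,11-trimethyl-3-vinyldodeca-6,10-diene-1,9-dione (23)

## The problem

Target 23 is an open chain attached to a resorcinol ring. Numbered from the aryl ketone carbon C1, it runs through C2, the quaternary carbon C3 (methyl and vinyl), C4 and C5, the E-trisubstituted alkene C6=C7, C8, the ketone C9 and the enone alkene C10=C11. C3 is the only stereocentre, so no neighbouring centre can direct it. It has to come from a catalyst or from a temporary stereocentre that is erased afterwards. Its two methylene arms (C2 and C4) differ only two atoms out, so the step that creates C3 must tell apart groups of similar size. C6=C7, C8 and C9 make up a β,γ-unsaturated ketone that moves into conjugation under acid or base, and the C9/C10=C11 enone is a Michael acceptor. The vinyl group and the trisubstituted alkene rule out strong acids, hydrogenation and unselective hydroboration. The resorcinol is acidic, nucleophilic and easily oxidised; it has to stay masked through organometallic and palladium chemistry and be released last under conditions the skipped dienone tolerates. The enabling feature is that the vinyl carbons and C3 form an allyl unit next to the C3–C4 bond. Attack of a C4 nucleophile on the γ-carbon of a Cl–CH2–CH=C3 electrophile therefore forms C3–C4, the vinyl group and the stereocentre in one event, and C4–C8 is a plain primary alkyl group that hydroboration can supply.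

## Retrosynthesis

**Unmasking (23 from 22).** The two aryl O–Si bonds are cut last. Free phenols would quench the aryl Grignard reagent 17, intercept the acylpalladium species of step 16 and react in the chlorination of step 15. Silyl ethers are chosen because fluoride at 0 °C removes them, whereas methyl or acetal ethers would need acids that move the C6=C7 alkene into conjugation. The forward reaction must be complete without conditions basic enough to enolise C8.

**Skipped dienone (22 from 21, 20 and 19).** The C8–C9 and C9–C10 bonds are cut, with C9 coming from carbon monoxide and C10–C11 from an alkenyltin reagent. The neighbouring cuts (aldol or acyl-anion alkylation) need strong base beside the enolisable aryl ketone. The carbonylative coupling is neutral and places the most fragile motif late. Chloride 21 lacks five carbons and the enone; it comes from allylic alcohol 20, and 20 from the 4-methoxybenzyl ether 19. The forward step needs CO insertion to outrun direct coupling, retention of the E geometry at C6=C7 and no double-bond migration.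

**Aryl ketone (19 from 18, from 14 and 17).** The C1–aryl bond is cut. Friedel–Crafts acylation of a resorcinol would need acids the alkenes cannot bear, so an aryl nucleophile is added to aldehyde 14 and carbinol 18 is oxidised. This removes the whole arene from the chain fragment. Grignard reagent 17 comes from bromide 16, the bis-silyl ether of 4-bromoresorcinol (15). The aryl metal carries an ortho silyloxy group that must not migrate, which is why triisopropylsilyl groups are used.

**Oxidation level at C1 (14 from 13 from 12).** These are functional-group changes only. In 12 the C1 oxygen is a tert-butyldimethylsilyl ether and the C8 oxygen a 4-methoxybenzyl ether, so each terminus can be opened on its own. The benzyl ether survives fluoride, periodinane and the Grignard addition.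

**Key cut (12 from 5 and 11).** The C3–C4 bond is cut. A cut at C2–C3 (sigmatropic) or at C3–vinyl (conjugate addition) leaves the C4–C8 chain in one piece with an unfunctionalised C8 that must be oxidised late. The C3–C4 cut divides 12 into two six-carbon pieces, allylic chloride 5 and alkylborane 11. Neither has a stereocentre, and each has one alkene of fixed geometry and one protected oxygen. The forward reaction must be γ-selective and enantioface-selective, and 5 must be geometrically pure E.

**Chloride 5 (from 4, 2 and 1).** The bonds from the alkyne carbons of 2 to the methyl group and to the hydroxymethyl carbon are cut. Syn carbometallation of a terminal alkyne fixes the E geometry in one operation, whereas olefination of the corresponding methyl ketone would give E/Z mixtures. Silyl ether 2 comes from but-3-yn-1-ol (1).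

**Borane 11 (from 10, 9, 8, 6 and 7).** The B–C4 bond is cut back to diene 10, and the C6=C7 bond to acrolein (6) and the stabilised ylide 7 by way of ester 8 and alcohol 9. The Wittig reaction gives the E alkene, and 9-BBN must select the terminal alkene of the diene.

## Roads not taken

**Alternative 1: chirality-transfer Claisen rearrangement.** This road cuts C2–C3. Heating the 1-arylvinyl ether A1 of an (R)-configured α-silyl allylic carbinol should give aryl ketone A2 through a chair transition state with the silyl group equatorial.
- Merits: the quaternary centre is set by chirality transfer, independent of any catalyst. The aryl ketone appears in the same step, so the Grignard addition and reoxidation of the chosen plan (steps 12 and 13) are not needed. In both respects this road is better.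
- Weak points: A1 needs an asymmetric acylsilane reduction and the enol etherification of a hindered, Brook-prone secondary alcohol. The E-vinylsilane of A2 must be protodesilylated beside an acid-sensitive trisubstituted alkene. A2 ends in a prenyl group, so C8 has to be oxidised late by allylic C–H oxidation, in a molecule with several allylic positions and an enolisable ketone.
- Comparison: the chosen plan is less certain in its stereo-defining step. Against that it carries the C8 oxygen from the start, needs no C–H oxidation and is convergent.

**Alternative 2: late carbonylative three-component coupling as the central step.** This road cuts C8–C9 and C9–C10. Allylic chloride A3, CO and the isobutenyltin reagent of step 16 would be joined under Pd(dba)2 and PPh3 to give dione A4.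
- Merits: the skipped dienone is made last under neutral conditions, and the reaction is convergent. The chosen plan uses the same reaction in step 16, so the two are equal in the endgame.
- Weak points: as a strategy it does not say how the C3 stereocentre in A3 arises, so the main stereochemical problem is postponed. Its risks (alkene geometry, coupling without CO) fall on the most advanced material.
- Comparison: the chosen plan adds a defined catalytic origin for C3 and places the strategic risk earlier, on six-carbon fragments.

**Alternative 3: enantioselective conjugate vinylation.** This road cuts the C3–vinyl bond. A dialkyl(vinyl)aluminium reagent would add to the β-carbon of the E-configured aryl enone A5 under CuCl2·2H2O and a chiral sulfonate-bearing imidazolinium salt, giving ketone A6.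
- Merits: A5 is a geranyl-type enone reachable in very few steps, and the aryl ketone is in place before the stereocentre is made. To the quaternary centre this road is clearly shorter than the chosen one.
- Weak points: the ortho silyloxy group twists and crowds the carbonyl that the catalyst must bind. Lewis-acid-induced E/Z isomerisation of A5 would erode selectivity. A6 again ends in a prenyl group, so it needs the same late allylic oxidation at C8 as Alternative 1.
- Comparison: the chosen plan is longer. It sets against this a C8 oxygen installed from the start and enantio-discrimination at a small, unhindered allylic chloride.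

Key step: step 8

Remark on the chemistry: tributyl(2-methylprop-1-enyl)stannane and the enantiopure hydroxy-bearing imidazolinium salt are taken as available reagents, and 9-BBN is used as its dimer.

## Route

Step 1
Reactants: 1 but-3-yn-1-ol
Product: 2 tert-butyl(but-3-yn-1-yloxy)dimethylsilane
Conditions: TBSCl, imidazole, CH2Cl2, 0 °C → rt
Reagents that add atoms: tert-butyldimethylsilyl chloride, CC(C)(C)[Si](C)(C)Cl
Why: Imidazole-mediated silylation of a primary alcohol; the silyl ether masks the C1 oxygen through the organoaluminium step, the chlorination and the basic borate coupling.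

Step 2
Reactants: 2 tert-butyl(but-3-yn-1-yloxy)dimethylsilane
Product: 4 (E)-5-(tert-butyldimethylsilyloxy)-3-methylpent-2-en-1-ol, via alkenyldimethylalane 3 (not isolated)
Conditions: Me3Al, Cp2ZrCl2 (0.2 equiv), CH2Cl2, 0 °C → rt; then (CH2O)n, THF, 0 °C → rt
Reagents that add atoms: trimethylaluminium, C[Al](C)C; paraformaldehyde (as formaldehyde), C=O
Why: Zirconium-catalysed methylalumination (Negishi carboalumination) adds methyl and aluminium syn across the terminal alkyne with methyl on the internal carbon, so alane 3 is E; hydroxymethylation of the Al–C bond with formaldehyde proceeds with retention and should give the E-allylic alcohol.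

Step 3
Reactants: 4 (E)-5-(tert-butyldimethylsilyloxy)-3-methylpent-2-en-1-ol
Product: 5 (E)-tert-butyl[(5-chloro-3-methylpent-3-en-1-yl)oxy]dimethylsilane
Conditions: PPh3, Cl3CC(O)CCl3, CH2Cl2, −20 → 0 °C
Reagents that add atoms: hexachloroacetone, ClC(Cl)(Cl)C(=O)C(Cl)(Cl)Cl
Why: Appel-type chlorination; chloride displaces the alkoxyphosphonium group at the primary carbon under neutral conditions, so neither allylic transposition nor loss of the E geometry is expected and the silyl ether is untouched.

Step 4
Reactants: 6 acrolein; 7 ethyl 2-(triphenylphosphoranylidene)propanoate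
Product: 8 ethyl (E)-2-methylpenta-2,4-dienoate
Conditions: CH2Cl2, 0 °C → rt
Reagents that add atoms: none
Why: Wittig olefination with a stabilised α-methyl ylide gives the E-trisubstituted enoate and reacts at the aldehyde carbon in preference to conjugate addition.

Step 5
Reactants: 8 ethyl (E)-2-methylpenta-2,4-dienoate
Product: 9 (E)-2-methylpenta-2,4-dien-1-ol
Conditions: i-Bu2AlH (2.2 equiv), CH2Cl2, −78 → 0 °C
Reagents that add atoms: none
Why: Hydride reduction of the conjugated ester by 1,2-delivery gives the allylic alcohol and leaves the diene and its geometry alone.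

Step 6
Reactants: 9 (E)-2-methylpenta-2,4-dien-1-ol
Product: 10 1-methoxy-4-({[(E)-2-methylpenta-2,4-dien-1-yl]oxy}methyl)benzene
Conditions: NaH, 4-methoxybenzyl chloride, Bu4NI (cat.), THF, 0 °C → rt
Reagents that add atoms: 4-methoxybenzyl chloride, COc1ccc(CCl)cc1
Why: Williamson etherification; the basic conditions avoid ionising the dienylic alcohol, which acid-catalysed benzylation would risk.

Step 7
Reactants: 10 1-methoxy-4-({[(E)-2-methylpenta-2,4-dien-1-yl]oxy}methyl)benzene
Product: 11 9-[(E)-5-(4-methoxybenzyloxy)-4-methylpent-3-en-1-yl]-9-borabicyclo[3.3.1]nonane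
Conditions: 9-BBN dimer (0.5 equiv), THF, 0 → 50 °C; concentrated under argon and used without purification
Reagents that add atoms: 9-borabicyclo[3.3.1]nonane, B1C2CCCC1CCC2
Why: Anti-Markovnikov hydroboration; 9-BBN is very sensitive to substitution, so boron should go to the terminal carbon of the monosubstituted alkene and leave the trisubstituted alkene, as in hydroborations of 4-substituted 1,3-dienes to homoallylic boranes.

Step 8
Reactants: 5 (E)-tert-butyl[(5-chloro-3-methylpent-3-en-1-yl)oxy]dimethylsilane; 11 9-[(E)-5-(4-methoxybenzyloxy)-4-methylpent-3-en-1-yl]-9-borabicyclo[3.3.1]nonane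
Product: 12 (R,E)-tert-butyl{[8-(4-methoxybenzyloxy)-3,7-dimethyl-3-vinyloct-6-en-1-yl]oxy}dimethylsilane
Conditions: CuCl (10 mol %), chiral 2-hydroxyaryl-substituted imidazolinium salt (12 mol %), KOMe (1.5 equiv), 11 (1.5 equiv), 1,4-dioxane, 25 °C
Reagents that add atoms: none
Why: KOMe adds to boron of 11 to give a methoxyborate, which passes its primary alkyl group to monovalent copper bound to the chiral carbene generated from CuCl, the imidazolinium salt and base. The alkylcopper species attacks 5 at the γ-carbon anti to chloride (SN2′), and the trivalent allylcopper intermediate eliminates reductively before it can shift to the α-bound isomer, so C3–C4, the vinyl group and the stereocentre arise together. The closest known reaction type is the copper and chiral carbene catalysed γ-selective allyl–alkyl coupling of alkyl-9-BBN reagents with γ,γ-disubstituted primary allyl chlorides, applied here within its substrate class. No ring is closed. The stereocentre C3 is set by the catalyst alone: the ligand enantiomer is chosen so that the alkyl group arrives on the Re face of the γ-carbon of 5, which corresponds to R in 12. The step needs γ over α regioselectivity, which the ligated copper centre provides by bonding through the alkene of a primary chloride. It also needs enantioface selectivity, which rests on the size difference between the methyl group and the silyloxyethyl arm and on the geometric purity of 5 from step 2, because the Z isomer would present the opposite face. Both partners carry only ethers, which the borate conditions tolerate.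

Step 9
Reactants: 12 (R,E)-tert-butyl{[8-(4-methoxybenzyloxy)-3,7-dimethyl-3-vinyloct-6-en-1-yl]oxy}dimethylsilane
Product: 13 (R,E)-8-(4-methoxybenzyloxy)-3,7-dimethyl-3-vinyloct-6-en-1-ol
Conditions: Bu4NF, THF, 0 °C → rt
Reagents that add atoms: none
Why: Fluoride-driven cleavage of the primary silyl ether; the benzyl ether and the alkenes are inert and the quaternary centre cannot epimerise.

Step 10
Reactants: 13 (R,E)-8-(4-methoxybenzyloxy)-3,7-dimethyl-3-vinyloct-6-en-1-ol
Product: 14 (R,E)-8-(4-methoxybenzyloxy)-3,7-dimethyl-3-vinyloct-6-enal
Conditions: Dess–Martin periodinane, CH2Cl2, 0 °C → rt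
Reagents that add atoms: none
Why: Dess–Martin oxidation stops at the aldehyde under near-neutral conditions; the aldehyde has no α-stereocentre and its β-carbon is quaternary, so nothing can be scrambled.

Step 11
Reactants: 15 4-bromoresorcinol
Product: 16 1-bromo-2,4-bis(triisopropylsilyloxy)benzene
Conditions: TIPSCl (2.4 equiv), imidazole, DMF, rt → 40 °C
Reagents that add atoms: triisopropylsilyl chloride, CC(C)[Si](Cl)(C(C)C)C(C)C
Why: Imidazole-mediated silylation of both phenols; the bulky triisopropylsilyl group is chosen because it resists migration from oxygen to the ortho carbanion of 17 and to the benzylic alkoxide formed in step 12.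

Step 12
Reactants: 16 1-bromo-2,4-bis(triisopropylsilyloxy)benzene; 14 (R,E)-8-(4-methoxybenzyloxy)-3,7-dimethyl-3-vinyloct-6-enal
Product: 18 (3R,6E)-1-[2,4-bis(triisopropylsilyloxy)phenyl]-8-(4-methoxybenzyloxy)-3,7-dimethyl-3-vinyloct-6-en-1-ol, via arylmagnesium bromide 17 (not isolated)
Conditions: 16 (1.3 equiv), Mg turnings, LiCl, THF, 25 °C; then 14, −40 → 0 °C; aq. NH4Cl
Reagents that add atoms: none
Why: Magnesium insertion, which LiCl accelerates for the electron-rich bromide, gives the Grignard reagent, and this adds 1,2 to the unhindered aldehyde. The new carbinol centre is formed without control as a mixture of C1 epimers, which does not matter because step 13 removes it.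

Step 13
Reactants: 18 (3R,6E)-1-[2,4-bis(triisopropylsilyloxy)phenyl]-8-(4-methoxybenzyloxy)-3,7-dimethyl-3-vinyloct-6-en-1-ol
Product: 19 (R,E)-1-[2,4-bis(triisopropylsilyloxy)phenyl]-8-(4-methoxybenzyloxy)-3,7-dimethyl-3-vinyloct-6-en-1-one
Conditions: Dess–Martin periodinane, CH2Cl2, 0 °C → rt
Reagents that add atoms: none
Why: Dess–Martin oxidation of a hindered secondary benzylic alcohol to the aryl ketone; both C1 epimers converge on one compound.

Step 14
Reactants: 19 (R,E)-1-[2,4-bis(triisopropylsilyloxy)phenyl]-8-(4-methoxybenzyloxy)-3,7-dimethyl-3-vinyloct-6-en-1-one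
Product: 20 (R,E)-1-[2,4-bis(triisopropylsilyloxy)phenyl]-8-hydroxy-3,7-dimethyl-3-vinyloct-6-en-1-one
Conditions: DDQ (1.2 equiv), CH2Cl2/pH 7 buffer (10:1), 0 °C
Reagents that add atoms: none
Why: Oxidative cleavage of the 4-methoxybenzyl ether by hydride abstraction to an oxocarbenium ion and hydrolysis. The acyl group deactivates the silylated resorcinol ring, and short exposure at 0 °C should limit oxidation of the liberated allylic alcohol.

Step 15
Reactants: 20 (R,E)-1-[2,4-bis(triisopropylsilyloxy)phenyl]-8-hydroxy-3,7-dimethyl-3-vinyloct-6-en-1-one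
Product: 21 (R,E)-1-[2,4-bis(triisopropylsilyloxy)phenyl]-8-chloro-3,7-dimethyl-3-vinyloct-6-en-1-one
Conditions: PPh3, Cl3CC(O)CCl3, CH2Cl2, −20 → 0 °C
Reagents that add atoms: hexachloroacetone, ClC(Cl)(Cl)C(=O)C(Cl)(Cl)Cl
Why: Appel-type chlorination as in step 3; the neutral, cold conditions should leave the ketone, the aryl silyl ethers and the C6=C7 geometry unchanged.

Step 16
Reactants: 21 (R,E)-1-[2,4-bis(triisopropylsilyloxy)phenyl]-8-chloro-3,7-dimethyl-3-vinyloct-6-en-1-one
Product: 22 (R,E)-1-[2,4-bis(triisopropylsilyloxy)phenyl]-3,7,11-trimethyl-3-vinyldodeca-6,10-diene-1,9-dione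
Conditions: CO (3 atm), Bu3SnCH=CMe2 (1.2 equiv), Pd(dba)2 (5 mol %), PPh3 (10 mol %), THF, 50 °C
Reagents that add atoms: carbon monoxide, [C-]#[O+]; tributyl(2-methylprop-1-enyl)stannane, CCCC[Sn](CCCC)(CCCC)C=C(C)C
Why: Carbonylative Stille coupling: zerovalent palladium ionises the allylic chloride to an allylpalladium chloride, CO inserts at the primary terminus, and transmetallation with the alkenylstannane followed by reductive elimination forms C9–C10. The reaction is known for primary allylic chlorides with coupling at the less substituted end and retention of alkene geometry, and its neutral medium should not move the β,γ-alkene into conjugation.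

Step 17
Reactants: 22 (R,E)-1-[2,4-bis(triisopropylsilyloxy)phenyl]-3,7,11-trimethyl-3-vinyldodeca-6,10-diene-1,9-dione
Product: 23 (R,E)-1-(2,4-dihydroxyphenyl)-3,7,11-trimethyl-3-vinyldodeca-6,10-diene-1,9-dione
Conditions: HF·pyridine, pyridine, THF, 0 °C → rt
Reagents that add atoms: none
Why: Fluoride-mediated desilylation; both aryl silyl ethers are activated as leaving groups by the ortho and para acyl group, and the pyridine-buffered medium should be too mild to isomerise the skipped dienone or touch C3.

## Compound list

1 | but-3-yn-1-ol | C#CCCO | starting material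
2 | tert-butyl(but-3-yn-1-yloxy)dimethylsilane | C#CCCO[Si](C)(C)C(C)(C)C | intermediate
3 | (E)-[4-(tert-butyldimethylsilyloxy)-2-methylbut-1-en-1-yl]dimethylalane | C[Al](C)/C=C(\C)CCO[Si](C)(C)C(C)(C)C | intermediate (not isolated)
4 | (E)-5-(tert-butyldimethylsilyloxy)-3-methylpent-2-en-1-ol | OC/C=C(\C)CCO[Si](C)(C)C(C)(C)C | intermediate
5 | (E)-tert-butyl[(5-chloro-3-methylpent-3-en-1-yl)oxy]dimethylsilane | ClC/C=C(\C)CCO[Si](C)(C)C(C)(C)C | intermediate
6 | acrolein (prop-2-enal) | C=CC=O | starting material
7 | ethyl 2-(triphenylphosphoranylidene)propanoate | CCOC(=O)C(C)=P(c1ccccc1)(c1ccccc1)c1ccccc1 | starting material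
8 | ethyl (E)-2-methylpenta-2,4-dienoate | C=C/C=C(\C)C(=O)OCC | intermediate
9 | (E)-2-methylpenta-2,4-dien-1-ol | C=C/C=C(\C)CO | intermediate
10 | 1-methoxy-4-({[(E)-2-methylpenta-2,4-dien-1-yl]oxy}methyl)benzene | C=C/C=C(\C)COCc1ccc(OC)cc1 | intermediate
11 | 9-[(E)-5-(4-methoxybenzyloxy)-4-methylpent-3-en-1-yl]-9-borabicyclo[3.3.1]nonane | COc1ccc(COC/C(C)=C/CCB2C3CCCC2CCC3)cc1 | intermediate
12 | (R,E)-tert-butyl{[8-(4-methoxybenzyloxy)-3,7-dimethyl-3-vinyloct-6-en-1-yl]oxy}dimethylsilane | C=C[C@](C)(CC/C=C(\C)COCc1ccc(OC)cc1)CCO[Si](C)(C)C(C)(C)C | intermediate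
13 | (R,E)-8-(4-methoxybenzyloxy)-3,7-dimethyl-3-vinyloct-6-en-1-ol | C=C[C@](C)(CC/C=C(\C)COCc1ccc(OC)cc1)CCO | intermediate
14 | (R,E)-8-(4-methoxybenzyloxy)-3,7-dimethyl-3-vinyloct-6-enal | C=C[C@](C)(CC/C=C(\C)COCc1ccc(OC)cc1)CC=O | intermediate
15 | 4-bromoresorcinol (4-bromobenzene-1,3-diol) | Oc1ccc(Br)c(O)c1 | starting material
16 | 1-bromo-2,4-bis(triisopropylsilyloxy)benzene | Brc1ccc(O[Si](C(C)C)(C(C)C)C(C)C)cc1O[Si](C(C)C)(C(C)C)C(C)C | intermediate
17 | [2,4-bis(triisopropylsilyloxy)phenyl]magnesium bromide | Br[Mg]c1ccc(O[Si](C(C)C)(C(C)C)C(C)C)cc1O[Si](C(C)C)(C(C)C)C(C)C | intermediate (not isolated)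
18 | (3R,6E)-1-[2,4-bis(triisopropylsilyloxy)phenyl]-8-(4-methoxybenzyloxy)-3,7-dimethyl-3-vinyloct-6-en-1-ol, mixture of C1 epimers | C=C[C@](C)(CC/C=C(\C)COCc1ccc(OC)cc1)CC(O)c1ccc(O[Si](C(C)C)(C(C)C)C(C)C)cc1O[Si](C(C)C)(C(C)C)C(C)C | intermediate
19 | (R,E)-1-[2,4-bis(triisopropylsilyloxy)phenyl]-8-(4-methoxybenzyloxy)-3,7-dimethyl-3-vinyloct-6-en-1-one | C=C[C@](C)(CC/C=C(\C)COCc1ccc(OC)cc1)CC(=O)c1ccc(O[Si](C(C)C)(C(C)C)C(C)C)cc1O[Si](C(C)C)(C(C)C)C(C)C | intermediate
20 | (R,E)-1-[2,4-bis(triisopropylsilyloxy)phenyl]-8-hydroxy-3,7-dimethyl-3-vinyloct-6-en-1-one | C=C[C@](C)(CC/C=C(\C)CO)CC(=O)c1ccc(O[Si](C(C)C)(C(C)C)C(C)C)cc1O[Si](C(C)C)(C(C)C)C(C)C | intermediate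
21 | (R,E)-1-[2,4-bis(triisopropylsilyloxy)phenyl]-8-chloro-3,7-dimethyl-3-vinyloct-6-en-1-one | C=C[C@](C)(CC/C=C(\C)CCl)CC(=O)c1ccc(O[Si](C(C)C)(C(C)C)C(C)C)cc1O[Si](C(C)C)(C(C)C)C(C)C | intermediate
22 | (R,E)-1-[2,4-bis(triisopropylsilyloxy)phenyl]-3,7,11-trimethyl-3-vinyldodeca-6,10-diene-1,9-dione | C=C[C@](C)(CC/C=C(\C)CC(=O)C=C(C)C)CC(=O)c1ccc(O[Si](C(C)C)(C(C)C)C(C)C)cc1O[Si](C(C)C)(C(C)C)C(C)C | intermediate
23 | (R,E)-1-(2,4-dihydroxyphenyl)-3,7,11-trimethyl-3-vinyldodeca-6,10-diene-1,9-dione | C=C[C@](C)(CC/C=C(\C)CC(=O)C=C(C)C)CC(=O)c1ccc(O)cc1O | target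

## Step count and risks

Total: 17 steps. Longest linear sequence: 13 steps, from acrolein (6) through steps 4–10 and 12–17. The branch from but-3-yn-1-ol (1) joins after 3 steps and the arene branch after 1 step.

**Step 8 (key step).**
- Most likely failure: insufficient enantioface discrimination, because the γ-carbon of 5 carries two small sp3 groups (methyl and a 2-silyloxyethyl arm), or leakage to α-substitution if the allylcopper intermediate equilibrates before reductive elimination.
- The absolute sense also has to be fixed by choosing the ligand enantiomer.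
- Fallback, from alcohol 4 and diene 10, rejoining at 12: the same C3–C4 bond is made by the copper-catalysed enantioselective SN2′ alkylation of an allylic phosphate with a dialkylzinc reagent. This is a different reaction class, in which control rests on a chelating anionic ligand and a zinc-bound phosphate leaving group, not on a borate. Alcohol 4 would be phosphorylated with ClP(O)(OEt)2 and pyridine to (E)-5-(tert-butyldimethylsilyloxy)-3-methylpent-2-en-1-yl diethyl phosphate F1. Diene 10 would be hydroborated with Et2BH to diethyl[(E)-5-(4-methoxybenzyloxy)-4-methylpent-3-en-1-yl]borane F2, and boron–zinc exchange with Et2Zn would give bis[(E)-5-(4-methoxybenzyloxy)-4-methylpent-3-en-1-yl]zinc F3. F1 and F3 would then be joined with (CuOTf)2·C6H6 and a chiral sulfonate-bearing imidazolinium salt in THF at −15 °C to give 12.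

**Step 16.**
- Most likely failure: erosion of the C6=C7 geometry by syn/anti exchange in the 2-methyl-substituted allylpalladium intermediate.
- Also possible: coupling without CO insertion because the hindered β,β-disubstituted alkenyl group transfers slowly from tin, and migration of the β,γ-alkene into conjugation during prolonged heating.
- Fallback, from chloride 21, rejoining at 22: palladium and CO are avoided. Copper-mediated alkynylation of 21 with 2-methylbut-3-yn-2-ol (CuI, K2CO3, NaI, DMF, rt) should give (R,E)-1-[2,4-bis(triisopropylsilyloxy)phenyl]-11-hydroxy-3,7,11-trimethyl-3-vinyldodec-6-en-9-yn-1-one F4 by SN2 at the primary carbon. A Meyer–Schuster rearrangement of the tertiary propargylic alcohol with (Ph3P)AuNTf2 in toluene at rt should then move the oxygen to C9 and give the β,β-dimethyl enone 22.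

**Step 12.**
- Most likely failure: migration of the ortho silyl group from oxygen to the aryl carbanion or to the newly formed benzylic alkoxide.
- Also possible: sluggish magnesium insertion into the electron-rich bromide and enolisation of the aldehyde by the hindered, basic aryl reagent.
- Fallback, from aldehyde 14 and bromide 16, rejoining at ketone 19 (bypassing 18 and step 13): the ketone is made by acyl cross-coupling. Pinnick oxidation of 14 (NaClO2, NaH2PO4, 2-methylbut-2-ene, t-BuOH/H2O) would give (R,E)-8-(4-methoxybenzyloxy)-3,7-dimethyl-3-vinyloct-6-enoic acid F5. Steglich-type thioesterification with EtSH, EDC and DMAP would give S-ethyl (R,E)-8-(4-methoxybenzyloxy)-3,7-dimethyl-3-vinyloct-6-enethioate F6. Bromide 16 would be converted with Mg, LiCl and ZnCl2 in THF into [2,4-bis(triisopropylsilyloxy)phenyl]zinc chloride F7, in which the weakly basic carbon–zinc bond is trapped as it forms. Fukuyama coupling of F6 with F7 under PdCl2(PPh3)2 in toluene/THF at rt should give 19 directly, with no alkoxide next to the silyl ether.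

## Further compounds

F1 | step 8 | (E)-5-(tert-butyldimethylsilyloxy)-3-methylpent-2-en-1-yl diethyl phosphate | CCOP(=O)(OCC)OC/C=C(\C)CCO[Si](C)(C)C(C)(C)C
F2 | step 8 | diethyl[(E)-5-(4-methoxybenzyloxy)-4-methylpent-3-en-1-yl]borane | CCB(CC)CC/C=C(\C)COCc1ccc(OC)cc1
F3 | step 8 | bis[(E)-5-(4-methoxybenzyloxy)-4-methylpent-3-en-1-yl]zinc | [Zn](CC/C=C(\C)COCc1ccc(OC)cc1)CC/C=C(\C)COCc1ccc(OC)cc1
F4 | step 16 | (R,E)-1-[2,4-bis(triisopropylsilyloxy)phenyl]-11-hydroxy-3,7,11-trimethyl-3-vinyldodec-6-en-9-yn-1-one | C=C[C@](C)(CC/C=C(\C)CC#CC(C)(C)O)CC(=O)c1ccc(O[Si](C(C)C)(C(C)C)C(C)C)cc1O[Si](C(C)C)(C(C)C)C(C)C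
F5 | step 12 | (R,E)-8-(4-methoxybenzyloxy)-3,7-dimethyl-3-vinyloct-6-enoic acid | C=C[C@](C)(CC/C=C(\C)COCc1ccc(OC)cc1)CC(=O)O
F6 | step 12 | S-ethyl (R,E)-8-(4-methoxybenzyloxy)-3,7-dimethyl-3-vinyloct-6-enethioate | C=C[C@](C)(CC/C=C(\C)COCc1ccc(OC)cc1)CC(=O)SCC
F7 | step 12 | [2,4-bis(triisopropylsilyloxy)phenyl]zinc chloride | Cl[Zn]c1ccc(O[Si](C(C)C)(C(C)C)C(C)C)cc1O[Si](C(C)C)(C(C)C)C(C)C
A1 | alternative 1 | (R,E)-{1-[1-(2,4-bis(tert-butyldimethylsilyloxy)phenyl)vinyloxy]-3,7-dimethylocta-2,6-dien-1-yl}dimethyl(phenyl)silane | C=C(O[C@@H](/C=C(\C)CCC=C(C)C)[Si](C)(C)c1ccccc1)c1ccc(O[Si](C)(C)C(C)(C)C)cc1O[Si](C)(C)C(C)(C)C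
A2 | alternative 1 | (R,E)-1-[2,4-bis(tert-butyldimethylsilyloxy)phenyl]-3-{2-[dimethyl(phenyl)silyl]vinyl}-3,7-dimethyloct-6-en-1-one | C[Si](C)(c1ccccc1)/C=C/[C@](C)(CCC=C(C)C)CC(=O)c1ccc(O[Si](C)(C)C(C)(C)C)cc1O[Si](C)(C)C(C)(C)C
A3 | alternative 2 | (R,E)-1-[2,4-bis(tert-butyldimethylsilyloxy)phenyl]-8-chloro-3,7-dimethyl-3-vinyloct-6-en-1-one | C=C[C@](C)(CC/C=C(\C)CCl)CC(=O)c1ccc(O[Si](C)(C)C(C)(C)C)cc1O[Si](C)(C)C(C)(C)C
A4 | alternative 2 | (R,E)-1-[2,4-bis(tert-butyldimethylsilyloxy)phenyl]-3,7,11-trimethyl-3-vinyldodeca-6,10-diene-1,9-dione | C=C[C@](C)(CC/C=C(\C)CC(=O)C=C(C)C)CC(=O)c1ccc(O[Si](C)(C)C(C)(C)C)cc1O[Si](C)(C)C(C)(C)C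
A5 | alternative 3 | (E)-1-[2,4-bis(tert-butyldimethylsilyloxy)phenyl]-3,7-dimethylocta-2,6-dien-1-one | CC(C)=CCC/C(C)=C/C(=O)c1ccc(O[Si](C)(C)C(C)(C)C)cc1O[Si](C)(C)C(C)(C)C
A6 | alternative 3 | (R)-1-[2,4-bis(tert-butyldimethylsilyloxy)phenyl]-3,7-dimethyl-3-vinyloct-6-en-1-one | C=C[C@](C)(CCC=C(C)C)CC(=O)c1ccc(O[Si](C)(C)C(C)(C)C)cc1O[Si](C)(C)C(C)(C)C
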